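Readings and results are simulated for an exercise; scatter was added.

**The leftover.** In Monday's run, 34.7% of the electrophile is still left at the last reading, yet the target has stood near 43.2% since 50.0 min. Something other than electrophile has stopped it.

all flasks: electrophile 10 mM

|  | free base | protonated nucleophile | protic impurity | remark | time |
|---|---|---|---|---|---|
| Monday's | 0.81 equiv | 0.90 equiv | 0.20 mM | run made earlier |  |
| Wednesday's | 1.4 equiv | 0.90 equiv | 0.20 mM | run made earlier |  |
| Saturday's | 2.1 equiv | 0.90 equiv | 0.20 mM | run made earlier |  |
| violet | 1.00 equiv | 0.900 equiv | 0.200 mM |  | 2.5 h |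
| ochre | 2.00 equiv | 0.900 equiv | 0.200 mM |  | 2.5 h |

| run | time / min | electrophile / % | target / % |
|---|---|---|---|
| Monday's | 15.0 | 54.4 | 40.0 |
| Monday's | 30.0 | 49.1 | 41.4 |
| Monday's | 50.0 | 40.9 | 42.9 |
| Monday's | 60.0 | 40.8 | 43.0 |
| Monday's | 80.0 | 34.7 | 43.2 |
| Wednesday's | 15.0 | 28.9 | 67.0 |
| Wednesday's | 30.0 | 26.6 | 71.1 |
| Wednesday's | 50.0 | 24.4 | 69.1 |
| Wednesday's | 60.0 | 23.8 | 69.8 |
| Wednesday's | 80.0 | 22.0 | 71.8 |
| Saturday's | 6.00 | 31.5 | 68.8 |
| Saturday's | 12.0 | 22.9 | 77.1 |
| Saturday's | 20.0 | 13.6 | 83.3 |
| Saturday's | 40.0 | 11.7 | 85.8 |
| Saturday's | 80.0 | 9.0 | 85.1 |

(each reading ± 1 percentage point)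

* part of the electrophile that has reacted at the end, violet
* part of the electrophile that has reacted at the end, ochre
* what raising the equivalents of free base from its lowest to its highest value here does to the part of the electrophile that has reacted (changes below 5 percentage points count as none) (it rises / it falls / no change)



**The balance.** I suppose that one free base releases each protonated nucleophile and that the coupling gives one more acid to bind, so a target costs two free base. I also suppose that the protic impurity takes one nucleophile and so costs one free base. As fractions of the electrophile charged, the target ceiling is the smaller of two figures: free base minus impurity, divided by two, and protonated nucleophile minus impurity. For violet it is 49.0%, on the free base side, which makes free base the limiting reagent there. For ochre it is 88.0%, on the nucleophile side.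

**Second way.** Reading between Monday's and Wednesday's targets at 60.0 min gives violet 51.6%, a little above the ceiling. Wednesday's readings lie around its ceiling of 69.0%. Monday's ceiling is 39.5%, and its reading at 60.0 min stands 3.5 percentage points above it, which the scatter does not cover. So the balance cheats slightly for Monday's run, and I suspect that some acid stays off the free base. I commit to a violet target just above its ceiling. The electrophile beyond that goes by the slow loss seen in the runs.

**The forecast.** It gives 79% for violet and 92.5% for ochre, with the trend it rises, and reads that “each target seems to consume about 2 base”.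

**The result.** The flask gives 75.3% for violet and 92.1% for ochre, and the trend is it rises, by 17 points. The forecast holds.

    electrophile + nucleophile → acid set free + target (k = 55.3 M⁻¹ min⁻¹)
    nucleophile + acid set free ⇌ protonated nucleophile, settled at all times (K = 5.50 × 10⁵ M⁻¹)
    acid set free + free base ⇌ salt of the base, settled at all times (K = 4.90 × 10⁶ M⁻¹)
    2 electrophile → homo dimer (k = 0.576 M⁻¹ min⁻¹)
    nucleophile + protic impurity → quenched reagent (k = 682 M⁻¹ min⁻¹)

**What it means.** Violet's target reaches 53.0% against its ceiling of 49.0%. It also holds 0.802 mM of unbound acid set free, worth 4.01% of target in the balance, which closes the gap. Ochre's target reaches 87.9%, on its ceiling of 88.0%. The difference in equivalents of free base is the main reason for the gap between ochre at 92.1% and violet at 75.3%.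

**Second flask.** With 0.230 equiv of protonated nucleophile in violet's recipe, the ceiling moves to the nucleophile side at 21.0%. That flask gives 21.1% of target and 66.8% reacted.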